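**Retrosynthetic overview**

Target numbering used here: ring C1 (tertiary carbinol carrying the exocyclic C7H2OBz), C2 (CHOH), C3=C4, C5 and C6 (CHOAc).
Late stage: the C2 carbinol comes from hydroxyl-directed reduction of a C2 enone; the C3=C4 π-bond from E1cB loss of a C4 benzoate; the C2 ketone from ozonolysis of a silyl enol ether made from a sacrificial formyl group on C2.
Middle stage: C7H2O and the C4–O leaving group both come from hydride opening of a C1–C7(=O)–O–C4 lactone bridge; the cis-5,6-diol comes from osmylation of a 2-oxabicyclo[2.2.2]octene on its lactone face.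
Key disconnection: C1–C2 and the σ-bond C3–C4 together, by a catalytic enantioselective Diels–Alder reaction of 3-hydroxy-2-pyrone (supplies C1, C6, C5, C4, C7 and the C1 hydroxyl) with acrolein (supplies C2, C3). The enabling feature is the tertiary carbinol C1 with its oxygenated one-carbon branch C7, standing 1,4 to C4 across the six-membered carbocycle: the imprint of a pyrone O–C(=O) bridge.
Ring order: the carbocycle and the bridging lactone ring are formed together in step 1; the lactone ring is opened in step 4; no other ring is made.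

Key step: step 1

Assumption: of the two pseudoenantiomeric cinchona catalysts, the one that gives the (1R,4S) cycloadduct is used.
Remark: the formyl-bearing carbon of the cycloadduct (endo isomer drawn) may be an epimer mixture and the silyl enol ether a mixture of geometric isomers; both converge when that carbon becomes the ketone carbon.

**Route**

Step 1
Reactants: 1 3-hydroxy-2H-pyran-2-one; 2 acrolein
Product: 3 (1R,4S,5R)-4-hydroxy-3-oxo-2-oxabicyclo[2.2.2]oct-7-ene-5-carbaldehyde
Conditions: 9-O-benzylcupreidine or 9-O-benzylcupreine (10 mol %, pseudoenantiomer chosen for the configuration of 3), 2 (1.5 equiv, slow addition), Et2O/EtOAc, 0 °C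
Reagents that add atoms: none
Why: The quinuclidine nitrogen of the catalyst deprotonates the 3-hydroxyl of 1 and ion-pairs with the resulting 3-oxidopyrone (a HOMO-raised diene) while the 6'-hydroxyl hydrogen-bonds the formyl oxygen of 2, so that nucleophilic C6 of the pyrone bonds to the β-carbon of acrolein and its α-carbon bonds to C3 in an asynchronous [4+2] cycloaddition, creating the C1–C6 and C4–C5 bonds of 3, which are the C3–C4 and C1–C2 bonds of the target. The closest known reaction type is the amine-base-catalysed Diels–Alder reaction of 3-hydroxy-2-pyrones with electron-poor alkenes (enones, acrylates, acrylonitriles) under bifunctional cinchona catalysis. The six-membered carbocycle, and with it the 2-oxabicyclo[2.2.2]octene, is closed by intermolecular suprafacial [4+2] cycloaddition (in the stepwise limit, Michael addition followed by 6-exo-trig aldol closure). The bridgehead stereocentres C1 and C4 arise together and are fixed by the catalyst, which shields one face of the bound dienolate; C5 is expected endo but needs no control because it becomes sp2 in step 3. The step needs regioselectivity (formyl-bearing carbon next to the carbinol bridgehead), secured by the polarity of the 3-oxidopyrone (C6 nucleophilic, C3 electrophilic), and enantiofacial selectivity, secured by the catalyst.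

Step 2
Reactants: 3 (1R,4S,5R)-4-hydroxy-3-oxo-2-oxabicyclo[2.2.2]oct-7-ene-5-carbaldehyde
Product: 4 (1R,4R,5R,7S,8R)-4,7,8-trihydroxy-3-oxo-2-oxabicyclo[2.2.2]octane-5-carbaldehyde
Conditions: K2OsO4·2H2O (2 mol %), NMO, citric acid, t-BuOH/H2O, rt; crude product used at once
Reagents that add atoms: N-methylmorpholine N-oxide, C[N+]1([O-])CCOCC1; water, O
Why: Catalytic osmylation (NMO as reoxidant) is a suprafacial cis-dihydroxylation that should occur on the alkene face syn to the flat O–C(=O) bridge, the other face being screened by the substituted C5–C6 bridge, which sets both new carbinol centres (C7, C8) on the lactone side, while the acidic buffer suppresses lactone migration.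

Step 3
Reactants: 4 (1R,4R,5R,7S,8R)-4,7,8-trihydroxy-3-oxo-2-oxabicyclo[2.2.2]octane-5-carbaldehyde
Product: 5 (1R,4R,5R,6R)-4,5,6-tris(triethylsilyloxy)-8-[(triethylsilyloxy)methylidene]-2-oxabicyclo[2.2.2]octan-3-one
Conditions: TESOTf (5 equiv), Et3N, CH2Cl2, −78 → 0 °C
Reagents that add atoms: triethylsilyl trifluoromethanesulfonate, CC[Si](CC)(CC)OS(=O)(=O)C(F)(F)F
Why: Silyl triflate with amine base silylates the three hydroxyls and converts the enolisable aldehyde into its silyl enol ether (soft enolisation), which blocks retro-aldol and lactone migration and masks the future ketone as an alkene; no stereocentre is formed and the formyl-bearing carbon becomes sp2.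

Step 4
Reactants: 5 (1R,4R,5R,6R)-4,5,6-tris(triethylsilyloxy)-8-[(triethylsilyloxy)methylidene]-2-oxabicyclo[2.2.2]octan-3-one
Product: 6 (1R,2R,3R,4S)-4-(hydroxymethyl)-2,3,4-tris(triethylsilyloxy)-5-[(triethylsilyloxy)methylidene]cyclohexan-1-ol
Conditions: i-Bu2AlH (4 equiv), CH2Cl2, −78 → 0 °C; aq. potassium sodium tartrate work-up
Reagents that add atoms: none
Why: Aluminium hydride reduction of the lactone (through the lactol) gives the primary alcohol on the quaternary carbon and frees the secondary hydroxyl at the former bridgehead with retention, since no bond to a stereocentre is broken and silyl ethers and the silyl enol ether are inert to the hydride.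

Step 5
Reactants: 6 (1R,2R,3R,4S)-4-(hydroxymethyl)-2,3,4-tris(triethylsilyloxy)-5-[(triethylsilyloxy)methylidene]cyclohexan-1-ol
Product: 7 [(1S,2R,3R,4R)-4-(benzoyloxy)-1,2,3-tris(triethylsilyloxy)-6-[(triethylsilyloxy)methylidene]cyclohexyl]methyl benzoate
Conditions: BzCl (3 equiv), pyridine, DMAP (cat.), CH2Cl2, 0 °C → rt
Reagents that add atoms: benzoyl chloride, O=C(Cl)c1ccccc1
Why: Acylation of both free hydroxyls installs the primary benzoate of the target and turns the secondary hydroxyl into the leaving group for step 6, without touching any stereocentre.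

Step 6
Reactants: 7 [(1S,2R,3R,4R)-4-(benzoyloxy)-1,2,3-tris(triethylsilyloxy)-6-[(triethylsilyloxy)methylidene]cyclohexyl]methyl benzoate
Product: 9 [(1S,5R,6R)-2-oxo-1,5,6-tris(triethylsilyloxy)cyclohex-3-en-1-yl]methyl benzoate, via benzoyloxy ketone 8 (not isolated)
Conditions: O3, CH2Cl2, −78 °C; Me2S, −78 → 0 °C; then Et3N, 0 °C
Reagents that add atoms: ozone, [O-][O+]=O
Why: Ozonolysis of the electron-rich silyl enol ether excises the one-carbon mask and leaves the ring ketone, whose β-benzoate is then expelled by amine-induced E1cB elimination through the only enolate available (the CH2 side), which places the ring double bond regiospecifically without creating a stereocentre.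

Step 7
Reactants: 9 [(1S,5R,6R)-2-oxo-1,5,6-tris(triethylsilyloxy)cyclohex-3-en-1-yl]methyl benzoate
Product: 10 [(1S,5R,6R)-1,5,6-trihydroxy-2-oxocyclohex-3-en-1-yl]methyl benzoate
Conditions: HF·pyridine, THF/pyridine, 0 °C → rt
Reagents that add atoms: none
Why: Fluoride-driven cleavage of the three triethylsilyl ethers proceeds under mildly acidic conditions that leave the benzoate and the base-sensitive enone untouched and affect no stereocentre.

Step 8
Reactants: 10 [(1S,5R,6R)-1,5,6-trihydroxy-2-oxocyclohex-3-en-1-yl]methyl benzoate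
Product: 11 [(1S,5R,6R)-5,6-bis(acetyloxy)-1-hydroxy-2-oxocyclohex-3-en-1-yl]methyl benzoate
Conditions: Ac2O, pyridine, 0 °C → rt (no DMAP)
Reagents that add atoms: acetic anhydride, CC(=O)OC(C)=O
Why: The two secondary hydroxyls are acetylated while the hindered tertiary α-ketol hydroxyl does not react, and C2 needs no protection because it is still a ketone; no stereocentre is touched.

Step 9
Reactants: 11 [(1S,5R,6R)-5,6-bis(acetyloxy)-1-hydroxy-2-oxocyclohex-3-en-1-yl]methyl benzoate
Product: 12 [(1R,2S,5R,6R)-5,6-bis(acetyloxy)-1,2-dihydroxycyclohex-3-en-1-yl]methyl benzoate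
Conditions: Me4NBH(OAc)3, MeCN/AcOH (1:1), −30 → −10 °C
Reagents that add atoms: none
Why: In this hydroxyl-directed triacetoxyborohydride reduction (Saksena–Evans type) the tertiary hydroxyl exchanges onto boron and delivers hydride to the adjacent ketone from its own face, which should give 1,2-reduction and the trans-1,2-diol and so set the last stereocentre (C2, S) while esters and alkene stay intact.

**Compound list**

1 | 3-hydroxy-2H-pyran-2-one | O=C1OC=CC=C1O | starting material
2 | acrolein (prop-2-enal) | C=CC=O | starting material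
3 | (1R,4S,5R)-4-hydroxy-3-oxo-2-oxabicyclo[2.2.2]oct-7-ene-5-carbaldehyde | O=C1O[C@H]2C=C[C@]1(O)[C@H](C=O)C2 | intermediate
4 | (1R,4R,5R,7S,8R)-4,7,8-trihydroxy-3-oxo-2-oxabicyclo[2.2.2]octane-5-carbaldehyde | O=C1O[C@H]2[C@@H](O)[C@@H](O)[C@]1(O)[C@H](C=O)C2 | intermediate
5 | (1R,4R,5R,6R)-4,5,6-tris(triethylsilyloxy)-8-[(triethylsilyloxy)methylidene]-2-oxabicyclo[2.2.2]octan-3-one | O=C1O[C@H]2[C@@H](O[Si](CC)(CC)CC)[C@@H](O[Si](CC)(CC)CC)[C@]1(O[Si](CC)(CC)CC)C(=CO[Si](CC)(CC)CC)C2 | intermediate
6 | (1R,2R,3R,4S)-4-(hydroxymethyl)-2,3,4-tris(triethylsilyloxy)-5-[(triethylsilyloxy)methylidene]cyclohexan-1-ol | CC[Si](CC)(CC)O[C@@H]1[C@H](O[Si](CC)(CC)CC)[C@H](O)CC(=CO[Si](CC)(CC)CC)[C@]1(O[Si](CC)(CC)CC)CO | intermediate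
7 | [(1S,2R,3R,4R)-4-(benzoyloxy)-1,2,3-tris(triethylsilyloxy)-6-[(triethylsilyloxy)methylidene]cyclohexyl]methyl benzoate | CC[Si](CC)(CC)O[C@@H]1[C@H](O[Si](CC)(CC)CC)[C@H](OC(=O)c2ccccc2)CC(=CO[Si](CC)(CC)CC)[C@]1(O[Si](CC)(CC)CC)COC(=O)c1ccccc1 | intermediate
8 | [(1S,2R,3R,4R)-4-(benzoyloxy)-6-oxo-1,2,3-tris(triethylsilyloxy)cyclohexyl]methyl benzoate | CC[Si](CC)(CC)O[C@@H]1[C@H](O[Si](CC)(CC)CC)[C@H](OC(=O)c2ccccc2)CC(=O)[C@]1(O[Si](CC)(CC)CC)COC(=O)c1ccccc1 | intermediate (not isolated)
9 | [(1S,5R,6R)-2-oxo-1,5,6-tris(triethylsilyloxy)cyclohex-3-en-1-yl]methyl benzoate | CC[Si](CC)(CC)O[C@@H]1[C@H](O[Si](CC)(CC)CC)C=CC(=O)[C@]1(O[Si](CC)(CC)CC)COC(=O)c1ccccc1 | intermediate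
10 | [(1S,5R,6R)-1,5,6-trihydroxy-2-oxocyclohex-3-en-1-yl]methyl benzoate | O[C@@H]1[C@H](O)C=CC(=O)[C@]1(O)COC(=O)c1ccccc1 | intermediate
11 | [(1S,5R,6R)-5,6-bis(acetyloxy)-1-hydroxy-2-oxocyclohex-3-en-1-yl]methyl benzoate | CC(=O)O[C@@H]1[C@H](OC(C)=O)C=CC(=O)[C@]1(O)COC(=O)c1ccccc1 | intermediate
12 | [(1R,2S,5R,6R)-5,6-bis(acetyloxy)-1,2-dihydroxycyclohex-3-en-1-yl]methyl benzoate | CC(=O)O[C@@H]1[C@H](OC(C)=O)C=C[C@H](O)[C@]1(O)COC(=O)c1ccccc1 | target

**Step count and risks**

Total step count: 9. Longest linear sequence: 9 steps (fully linear from 1 and 2).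

Steps most likely to fail:

Step 1. What may go wrong: oligomerisation of the enal on the amine catalyst, reversal of the aldol-type closure, or weak enantiofacial discrimination. Fallback: the activation mode is inverted. The same partners are combined under iminium activation of the enal by a chiral primary amine salt (9-amino-9-deoxy-epi-quinidine or 9-amino-9-deoxy-epi-quinine, whichever series gives 3, with trifluoroacetic acid), the mode known for 2-pyrone/enone cycloadditions, which lowers the LUMO of the dienophile instead of raising the HOMO of the diene. This sets out from 1 and 2 and comes back to the route at 3; it makes no new compound (F0).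

Step 2. What may go wrong: migration of the lactone to the neighbouring new hydroxyl, or osmylation on the wrong alkene face. Fallback: the diol is installed last, on a monocyclic dienone, setting out from 3 and returning at 10. Double silylation of 3 (TESOTf, Et3N) gives the silyl enol ether lactone (1R,4S)-4-(triethylsilyloxy)-5-[(triethylsilyloxy)methylidene]-2-oxabicyclo[2.2.2]oct-7-en-3-one F1. i-Bu2AlH opens the lactone to the cyclohexenediol (1R,4S)-4-(hydroxymethyl)-4-(triethylsilyloxy)-5-[(triethylsilyloxy)methylidene]cyclohex-2-en-1-ol F2. Benzoylation gives the dibenzoate [(1S,4R)-4-(benzoyloxy)-1-(triethylsilyloxy)-6-[(triethylsilyloxy)methylidene]cyclohex-2-en-1-yl]methyl benzoate F3. Ozonolysis limited to the electron-rich enol ether gives the ketone [(1R,4R)-4-(benzoyloxy)-6-oxo-1-(triethylsilyloxy)cyclohex-2-en-1-yl]methyl benzoate F4, and Et3N-induced E1cB loss of benzoate gives the 6,6-disubstituted dienone [(1R)-6-oxo-1-(triethylsilyloxy)cyclohexa-2,4-dien-1-yl]methyl benzoate F5. OsO4/NMO should then dihydroxylate the distal double bond anti to the silyloxy group on the quaternary carbon, giving the diol [(1S,5R,6R)-5,6-dihydroxy-2-oxo-1-(triethylsilyloxy)cyclohex-3-en-1-yl]methyl benzoate F6. HF·pyridine returns the route at 10.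

Step 9. What may go wrong: hydride delivery to the wrong face, conjugate reduction, or acetyl migration in the acidic medium. Fallback: substrate direction is replaced by reagent control. Corey–Bakshi–Shibata reduction of 11 with the matching enantiomer of the B-methyl oxazaborolidine and BH3·SMe2 in THF at −40 °C is a 1,2-selective enone reduction whose facial sense is dictated by the catalyst. It sets out from 11 and comes back at 12 without any new compound (F0).

**Further compounds**

F0 | step 1 | none | none
F1 | step 2 | (1R,4S)-4-(triethylsilyloxy)-5-[(triethylsilyloxy)methylidene]-2-oxabicyclo[2.2.2]oct-7-en-3-one | O=C1O[C@H]2C=C[C@]1(O[Si](CC)(CC)CC)C(=CO[Si](CC)(CC)CC)C2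
F2 | step 2 | (1R,4S)-4-(hydroxymethyl)-4-(triethylsilyloxy)-5-[(triethylsilyloxy)methylidene]cyclohex-2-en-1-ol | OC[C@]1(O[Si](CC)(CC)CC)C=C[C@H](O)CC1=CO[Si](CC)(CC)CC
F3 | step 2 | [(1S,4R)-4-(benzoyloxy)-1-(triethylsilyloxy)-6-[(triethylsilyloxy)methylidene]cyclohex-2-en-1-yl]methyl benzoate | O=C(OC[C@]1(O[Si](CC)(CC)CC)C=C[C@H](OC(=O)c2ccccc2)CC1=CO[Si](CC)(CC)CC)c1ccccc1
F4 | step 2 | [(1R,4R)-4-(benzoyloxy)-6-oxo-1-(triethylsilyloxy)cyclohex-2-en-1-yl]methyl benzoate | O=C(OC[C@]1(O[Si](CC)(CC)CC)C=C[C@H](OC(=O)c2ccccc2)CC1=O)c1ccccc1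
F5 | step 2 | [(1R)-6-oxo-1-(triethylsilyloxy)cyclohexa-2,4-dien-1-yl]methyl benzoate | O=C(OC[C@]1(O[Si](CC)(CC)CC)C=CC=CC1=O)c1ccccc1
F6 | step 2 | [(1S,5R,6R)-5,6-dihydroxy-2-oxo-1-(triethylsilyloxy)cyclohex-3-en-1-yl]methyl benzoate | O=C(OC[C@]1(O[Si](CC)(CC)CC)[C@H](O)[C@H](O)C=CC1=O)c1ccccc1
F0 | step 9 | none | none
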